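**Plan**

- Retrosynthesis: the C6–OCH3 ether is cut last, back to 2-hydroxy-6-hexaprenyl-1,4-benzoquinone. The quinone ring is then cut at C1–C2 and at C5–C6 into a two-carbon piece (C6–C1, ethyl 1,3-dithiane-2-carboxylate, a masked glyoxylate acyl anion) and a four-carbon piece (C2–C5, a methyl alkynyl ketone that already carries the hexaprenyl chain on the future C2).
- Enabling feature: in the ring, C1=O and C4=O are 1,4-related, so C1–C2 joins two carbons of like (acceptor) polarity; it is made with C1 umpoled as a dithiane carbanion that adds to the ynone β-carbon. O–C6=C5–C4=O is a vinylogous ester (a 1,3-dicarbonyl), the retron of a Claisen closure by the ynone methyl group onto the donor's ester.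
- Forward: the C30 chain is joined first (two farnesyl units, C12–C13 bond by sulfone alkylation, then reductive desulfonylation) and extended by the C4 alkynyl ketone. The only ring is then closed in one Michael–Claisen annulation; dithiane removal and O-methylation finish the route.
- Stereochemistry: there are no stereocentres. Four of the five E olefins come unchanged from (2E,6E)-farnesyl building blocks; the fifth (chain C10=C11) comes from E-selective SeO2 allylic hydroxylation. Every later C–C bond is made at an sp3 carbon without allylic transposition.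

Key step: step 10

Assumption: all-E-hexaprenol is not counted as commercially available, so the C30 chain is assembled from (2E,6E)-farnesol and (2E,6E)-farnesyl bromide.
Shorthand: "hexaprenyl" means (2E,6E,10E,14E,18E)-3,7,11,15,19,23-hexamethyltetracosa-2,6,10,14,18,22-hexaen-1-yl.

**Route**

Step 1
Reactants: 1 (2E,6E)-farnesyl bromide
Product: 2 (2E,6E)-farnesyl p-tolyl sulfone
Conditions: p-TolSO2Na, DMF, 23 °C
Reagents that add atoms: sodium p-toluenesulfinate, Cc1ccc(cc1)S(=O)[O-].[Na+]
Why: SN2 S-alkylation of the soft sulfinate at the primary allylic bromide should give the sulfone without touching the E olefins (sulfinate alkylation).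

Step 2
Reactants: 3 (2E,6E)-farnesol
Product: 4 (2E,6E)-farnesyl acetate
Conditions: Ac2O, pyridine, DMAP (cat.), CH2Cl2, 0 to 23 °C
Reagents that add atoms: acetic anhydride, CC(=O)OC(C)=O
Why: DMAP-catalysed acetylation (nucleophilic acyl substitution) masks the allylic alcohol as an electron-poor ester that survives, and steers, the allylic oxidation of step 3.

Step 3
Reactants: 4 (2E,6E)-farnesyl acetate
Product: 5 (2E,6E,10E)-12-hydroxy-3,7,11-trimethyldodeca-2,6,10-trien-1-yl acetate
Conditions: SeO2 (0.1 equiv), t-BuOOH (3 equiv), salicylic acid (0.1 equiv), CH2Cl2, 0 to 23 °C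
Reagents that add atoms: tert-butyl hydroperoxide, CC(C)(C)OO (stoichiometric oxygen source); selenium dioxide, O=[Se]=O (catalytic oxygen carrier)
Why: Riley-type allylic hydroxylation (ene reaction, then [2,3]-sigmatropic shift) should attack the most electron-rich, terminal trisubstituted olefin at its E-methyl group, so that the 10E allylic alcohol geometry is set by the sigmatropic transition state while the acetate deactivates the C2 olefin.

Step 4
Reactants: 5 (2E,6E,10E)-12-hydroxy-3,7,11-trimethyldodeca-2,6,10-trien-1-yl acetate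
Product: 6 (2E,6E,10E)-12-bromo-3,7,11-trimethyldodeca-2,6,10-trien-1-yl acetate
Conditions: CBr4, PPh3, CH2Cl2, 0 °C
Reagents that add atoms: carbon tetrabromide, BrC(Br)(Br)Br
Why: Appel reaction, in which bromide displaces the alkoxyphosphonium group by SN2 at the primary allylic carbon, without allylic transposition and with the acetate untouched.

Step 5
Reactants: 2 (2E,6E)-farnesyl p-tolyl sulfone; 6 (2E,6E,10E)-12-bromo-3,7,11-trimethyldodeca-2,6,10-trien-1-yl acetate
Product: 7 (2E,6E,10E,14E,18E)-3,7,11,15,19,23-hexamethyl-13-(p-tolylsulfonyl)tetracosa-2,6,10,14,18,22-hexaen-1-yl acetate (racemic at C13)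
Conditions: 2, n-BuLi (1.0 equiv), THF/DMPU, −78 °C; then 6, −78 to −40 °C
Reagents that add atoms: none
Why: alkylation of the α-sulfonyl allyl carbanion at its α-carbon by the primary allylic bromide (SN2, sulfone coupling of the Julia/Biellmann kind) should join the two C15 units head to tail at −78 °C, where the acetate is not attacked; the sulfone-bearing C13 forms as a racemate and is erased in step 6.

Step 6
Reactants: 7 (2E,6E,10E,14E,18E)-3,7,11,15,19,23-hexamethyl-13-(p-tolylsulfonyl)tetracosa-2,6,10,14,18,22-hexaen-1-yl acetate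
Product: 9 all-E-hexaprenol [(2E,6E,10E,14E,18E)-3,7,11,15,19,23-hexamethyltetracosa-2,6,10,14,18,22-hexaen-1-ol], via C30 hydroxy sulfone 8 (not isolated)
Conditions: Pd(dppp)Cl2 (5 mol%), LiBHEt3 (4 equiv), THF, 0 °C
Reagents that add atoms: none
Why: LiBHEt3 should first cleave the acetate reductively; the allylic sulfone then ionises on zerovalent palladium (formed in situ from Pd(dppp)Cl2) to a π-allyl complex that takes hydride at the less substituted terminus, so the C14=C15 double bond keeps its position and E geometry (palladium-catalysed reductive desulfonylation).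

Step 7
Reactants: 9 all-E-hexaprenol
Product: 10 all-E-hexaprenyl bromide [(2E,6E,10E,14E,18E)-1-bromo-3,7,11,15,19,23-hexamethyltetracosa-2,6,10,14,18,22-hexaene]
Conditions: PBr3 (0.4 equiv), Et2O, 0 °C
Reagents that add atoms: phosphorus tribromide, BrP(Br)Br
Why: PBr3 should convert the primary allylic alcohol into the bromide by SN2 displacement of the phosphite ester at 0 °C, the standard halogenation of polyprenols, without E/Z or allylic isomerisation.

Step 8
Reactants: 10 all-E-hexaprenyl bromide; 11 (±)-but-3-yn-2-ol
Product: 12 (6E,10E,14E,18E,22E)-7,11,15,19,23,27-hexamethyloctacosa-6,10,14,18,22,26-hexaen-3-yn-2-ol (racemic at C2)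
Conditions: 11 (1.5 equiv), CuI (10 mol%), n-Bu4NI (10 mol%), K2CO3 (2 equiv), DMF/THF, 23 °C
Reagents that add atoms: none
Why: the copper acetylide formed from 11 with catalytic CuI and carbonate should displace the primary allylic bromide at the α-carbon (copper-catalysed allyl–alkynyl coupling), giving the skipped enyne with the 6E olefin intact; the carbinol centre stays racemic and is erased in step 9.

Step 9
Reactants: 12 (6E,10E,14E,18E,22E)-7,11,15,19,23,27-hexamethyloctacosa-6,10,14,18,22,26-hexaen-3-yn-2-ol
Product: 13 (6E,10E,14E,18E,22E)-7,11,15,19,23,27-hexamethyloctacosa-6,10,14,18,22,26-hexaen-3-yn-2-one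
Conditions: MnO2 (activated, 20 equiv), CH2Cl2, 23 °C
Reagents that add atoms: none
Why: activated MnO2 should oxidise the propargylic alcohol selectively under neutral heterogeneous conditions, which spare the base-sensitive skipped enyne methylene and the isolated olefins.

Step 10
Reactants: 13 (6E,10E,14E,18E,22E)-7,11,15,19,23,27-hexamethyloctacosa-6,10,14,18,22,26-hexaen-3-yn-2-one; 14 ethyl 1,3-dithiane-2-carboxylate
Product: 16 7-hydroxy-11-hexaprenyl-1,5-dithiaspiro[5.5]undeca-7,10-dien-9-one (enol form of the spiro-dithiane 7,9-dione), via Z-enone ester Michael adduct 15 (not isolated)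
Conditions: 14 (1.2 equiv), KOtBu (1.1 equiv), THF, −78 °C; then 13; then KOtBu (1.2 equiv), −78 to 0 °C; 1 M HCl work-up
Reagents that add atoms: none
Why: Proposed new method: the potassium enolate of 14, an ester-stabilised dithianyl carbanion that acts as a glyoxylate acyl-anion equivalent, should add 1,4 to the ynone at the alkyne carbon bearing the hexaprenyl CH2 (new bond = quinone C1–C2), tert-butanol relays the proton from the allenolate to give the Z-enone ester 15, and the methyl-ketone enolate of 15 then attacks the ester carbonyl and expels ethoxide (new bond = quinone C5–C6), which leaves 16 as its stabilised vinylogous-acid enolate and makes the sequence irreversible. The closest known reaction types are the Michael–Claisen [4+2] annulation of methyl alkenyl ketones with malonate-type donors to cyclohexane-1,3-diones and the conjugate addition of 2-alkoxycarbonyl-1,3-dithiane anions to conjugated ketones; new is their union on an alkynyl methyl ketone, so that the ring arrives at the hydroxyquinone oxidation level. The six-membered carbocycle closes in the Claisen step by a 6-(enolendo)-exo-trig attack of the methyl-ketone enolate carbon on the ester carbonyl. No stereocentre is formed (the spiro carbon carries two identical sulfur arms); the one geometric requirement, acetyl cis to the dithiane carbon, should be met because the E and Z enones interconvert under the basic conditions by reversible Michael addition and only the Z isomer can cyclise. The step needs 1,4-addition instead of 1,2-addition or deprotonation of the propargylic–allylic CH2 of 13, which the soft, fully substituted potassium enolate at −78 °C in the absence of free alkoxide should secure, and C- instead of O-acylation, which is secured because the dithiane carbon carries no hydrogen (no 2-pyrone can form) and an enol lactone formed by O-attack is reopened by alkoxide and funnelled to the far more stable 1,3-dione enolate.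

Step 11
Reactants: 16 7-hydroxy-11-hexaprenyl-1,5-dithiaspiro[5.5]undeca-7,10-dien-9-one
Product: 17 2-hydroxy-6-hexaprenylcyclohexa-2,5-diene-1,4-dione (2-hydroxy-6-hexaprenyl-1,4-benzoquinone)
Conditions: PhI(OCOCF3)2 (1.5 equiv), MeCN/H2O 9:1, 0 °C, 15 min
Reagents that add atoms: water, O
Why: oxidative dethioacetalisation with the trivalent-iodine reagent, in which sulfur should be activated far faster than the isolated olefins, the ring-opened thionium ion is trapped by water and collapses to the C1 carbonyl, and the dithiol is released as its disulfide.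

Step 12
Reactants: 17 2-hydroxy-6-hexaprenylcyclohexa-2,5-diene-1,4-dione
Product: 18 2-hexaprenyl-6-methoxycyclohexa-2,5-diene-1,4-dione (2-hexaprenyl-6-methoxy-1,4-benzoquinone, the target)
Conditions: TMSCHN2 (1.1 equiv), MeOH/toluene 1:4, 0 °C
Reagents that add atoms: (trimethylsilyl)diazomethane, C[Si](C)(C)C=[N+]=[N-]
Why: the vinylogous acid should protonate the diazoalkane, and the methyldiazonium ion formed on methanolysis alkylates the adjacent oxygen of the ion pair (diazoalkane O-methylation), giving the para-quinone vinylogous ester, the more stable of the two possible ethers.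

**Compound list**

1 | (2E,6E)-farnesyl bromide [(2E,6E)-1-bromo-3,7,11-trimethyldodeca-2,6,10-triene] | BrC/C=C(\C)CC/C=C(\C)CCC=C(C)C | starting material
2 | (2E,6E)-farnesyl p-tolyl sulfone | Cc1ccc(cc1)S(=O)(=O)C/C=C(\C)CC/C=C(\C)CCC=C(C)C | intermediate
3 | (2E,6E)-farnesol | OC/C=C(\C)CC/C=C(\C)CCC=C(C)C | starting material
4 | (2E,6E)-farnesyl acetate | CC(=O)OC/C=C(\C)CC/C=C(\C)CCC=C(C)C | intermediate
5 | (2E,6E,10E)-12-hydroxy-3,7,11-trimethyldodeca-2,6,10-trien-1-yl acetate | CC(=O)OC/C=C(\C)CC/C=C(\C)CC/C=C(\C)CO | intermediate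
6 | (2E,6E,10E)-12-bromo-3,7,11-trimethyldodeca-2,6,10-trien-1-yl acetate | CC(=O)OC/C=C(\C)CC/C=C(\C)CC/C=C(\C)CBr | intermediate
7 | (2E,6E,10E,14E,18E)-3,7,11,15,19,23-hexamethyl-13-(p-tolylsulfonyl)tetracosa-2,6,10,14,18,22-hexaen-1-yl acetate, racemic at C13 | CC(=O)OC/C=C(\C)CC/C=C(\C)CC/C=C(\C)CC(S(=O)(=O)c1ccc(C)cc1)/C=C(\C)CC/C=C(\C)CCC=C(C)C | intermediate
8 | (2E,6E,10E,14E,18E)-3,7,11,15,19,23-hexamethyl-13-(p-tolylsulfonyl)tetracosa-2,6,10,14,18,22-hexaen-1-ol, racemic at C13 (C30 hydroxy sulfone) | OC/C=C(\C)CC/C=C(\C)CC/C=C(\C)CC(S(=O)(=O)c1ccc(C)cc1)/C=C(\C)CC/C=C(\C)CCC=C(C)C | intermediate (not isolated)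
9 | all-E-hexaprenol, (2E,6E,10E,14E,18E)-3,7,11,15,19,23-hexamethyltetracosa-2,6,10,14,18,22-hexaen-1-ol | OC/C=C(\C)CC/C=C(\C)CC/C=C(\C)CC/C=C(\C)CC/C=C(\C)CCC=C(C)C | intermediate
10 | all-E-hexaprenyl bromide, (2E,6E,10E,14E,18E)-1-bromo-3,7,11,15,19,23-hexamethyltetracosa-2,6,10,14,18,22-hexaene | BrC/C=C(\C)CC/C=C(\C)CC/C=C(\C)CC/C=C(\C)CC/C=C(\C)CCC=C(C)C | intermediate
11 | (±)-but-3-yn-2-ol | CC(O)C#C | starting material
12 | (6E,10E,14E,18E,22E)-7,11,15,19,23,27-hexamethyloctacosa-6,10,14,18,22,26-hexaen-3-yn-2-ol, racemic at C2 | CC(O)C#CC/C=C(\C)CC/C=C(\C)CC/C=C(\C)CC/C=C(\C)CC/C=C(\C)CCC=C(C)C | intermediate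
13 | (6E,10E,14E,18E,22E)-7,11,15,19,23,27-hexamethyloctacosa-6,10,14,18,22,26-hexaen-3-yn-2-one | CC(=O)C#CC/C=C(\C)CC/C=C(\C)CC/C=C(\C)CC/C=C(\C)CC/C=C(\C)CCC=C(C)C | intermediate
14 | ethyl 1,3-dithiane-2-carboxylate | CCOC(=O)C1SCCCS1 | starting material
15 | ethyl 2-[(3Z,6E,10E,14E,18E,22E)-7,11,15,19,23,27-hexamethyl-2-oxooctacosa-3,6,10,14,18,22,26-heptaen-4-yl]-1,3-dithiane-2-carboxylate (Z-enone ester Michael adduct) | CCOC(=O)C1(SCCCS1)/C(C/C=C(\C)CC/C=C(\C)CC/C=C(\C)CC/C=C(\C)CC/C=C(\C)CCC=C(C)C)=C\C(C)=O | intermediate (not isolated)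
16 | 7-hydroxy-11-[(2E,6E,10E,14E,18E)-3,7,11,15,19,23-hexamethyltetracosa-2,6,10,14,18,22-hexaen-1-yl]-1,5-dithiaspiro[5.5]undeca-7,10-dien-9-one | OC1=CC(=O)C=C(C/C=C(\C)CC/C=C(\C)CC/C=C(\C)CC/C=C(\C)CC/C=C(\C)CCC=C(C)C)C12SCCCS2 | intermediate
17 | 2-hydroxy-6-[(2E,6E,10E,14E,18E)-3,7,11,15,19,23-hexamethyltetracosa-2,6,10,14,18,22-hexaen-1-yl]cyclohexa-2,5-diene-1,4-dione | OC1=CC(=O)C=C(C/C=C(\C)CC/C=C(\C)CC/C=C(\C)CC/C=C(\C)CC/C=C(\C)CCC=C(C)C)C1=O | intermediate
18 | 2-[(2E,6E,10E,14E,18E)-3,7,11,15,19,23-hexamethyltetracosa-2,6,10,14,18,22-hexaen-1-yl]-6-methoxycyclohexa-2,5-diene-1,4-dione | COC1=CC(=O)C=C(C/C=C(\C)CC/C=C(\C)CC/C=C(\C)CC/C=C(\C)CC/C=C(\C)CCC=C(C)C)C1=O | target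

**Totals and risks**

Total step count: 12. Longest linear sequence: 11 steps (3 to 18, steps 2 to 12); step 1 is the side branch.

Steps most likely to fail:

1. Step 10 (Proposed new method). What may go wrong: proton transfer from the propargylic–allylic CH2 of 13 (or of adduct 15) to the carbanion or to alkoxide, with allene/dienone isomerisation and migration of the first chain double bond; 1,2-addition to the ketone; O-acylation to an enol lactone that does not rearrange. Fallback (known chemistry; sets out from 10, returns at 18): the ring is bought instead of built. Commercial 2-methoxyphenol is protected (MOMCl, i-Pr2NEt, CH2Cl2) as 1-methoxy-2-(methoxymethoxy)benzene F1. Ortho-lithiation next to the acetal oxygen (n-BuLi, TMEDA, THF, 0 °C), transmetalation with CuBr·SMe2 and SN2 allylation with 10 should give 1-hexaprenyl-3-methoxy-2-(methoxymethoxy)benzene F2. Catalytic HCl in MeOH/THF removes the acetal to give 2-hexaprenyl-6-methoxyphenol F3. Para-oxidation of the phenol with (KSO3)2NO (KH2PO4 buffer, acetone/H2O) gives 18.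

2. Step 11. What may go wrong: attack of the trivalent-iodine oxidant, or of the CF3CO2H it releases, on the six trisubstituted olefins or on the enolised dione; oxidation at sulfur without C–S cleavage. Fallback (sets out from 16, returns at 17): selective mono-S-oxidation with NaIO4 (1 equiv, aq. MeOH/THF, 0 °C), which leaves olefins untouched, should give 7-hydroxy-11-hexaprenyl-1,5-dithiaspiro[5.5]undeca-7,10-dien-9-one 1-oxide F4 as a diastereomer mixture. The activated monosulfoxide is then hydrolysed with dilute HCl in aq. THF at 23 °C to 17.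

3. Step 12. What may go wrong: ambident alkylation giving the ortho-quinone ether at the C4 oxygen; 1,3-dipolar cycloaddition of the diazoalkane to the quinone C2=C3 bond; base-type cyclisation of the prenylquinone. Fallback (sets out from 17, returns at 18): acid-catalysed exchange with methanol (MeOH, cat. TsOH, 23 °C), a vinylogous Fischer esterification in which the C6–O bond, not the O–CH3 bond, is formed under thermodynamic control. No new compound arises (entry F0).

**Further compounds**

F1 | step 10 | 1-methoxy-2-(methoxymethoxy)benzene | COCOc1ccccc1OC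
F2 | step 10 | 1-[(2E,6E,10E,14E,18E)-3,7,11,15,19,23-hexamethyltetracosa-2,6,10,14,18,22-hexaen-1-yl]-3-methoxy-2-(methoxymethoxy)benzene | COCOc1c(OC)cccc1C/C=C(\C)CC/C=C(\C)CC/C=C(\C)CC/C=C(\C)CC/C=C(\C)CCC=C(C)C
F3 | step 10 | 2-[(2E,6E,10E,14E,18E)-3,7,11,15,19,23-hexamethyltetracosa-2,6,10,14,18,22-hexaen-1-yl]-6-methoxyphenol | COc1cccc(C/C=C(\C)CC/C=C(\C)CC/C=C(\C)CC/C=C(\C)CC/C=C(\C)CCC=C(C)C)c1O
F4 | step 11 | 7-hydroxy-11-[(2E,6E,10E,14E,18E)-3,7,11,15,19,23-hexamethyltetracosa-2,6,10,14,18,22-hexaen-1-yl]-1,5-dithiaspiro[5.5]undeca-7,10-dien-9-one 1-oxide (diastereomer mixture) | OC1=CC(=O)C=C(C/C=C(\C)CC/C=C(\C)CC/C=C(\C)CC/C=C(\C)CC/C=C(\C)CCC=C(C)C)C12SCCCS2=O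
F0 | step 12 | none | none
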